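**Plan**

Numbering (elemane type): C10 = quaternary ring carbon (methyl, vinyl C1=C2); C9 = ring CH2; C8 = ring carbon with the butenoate; C7 and C6 = ring-fusion carbons (C7 carries lactone carbon C11, C6 the lactone oxygen); C5 = ring carbon with the isopropenyl group (C4=C3); C12 = lactone carbonyl.
Retrosynthesis: cut the C8 ester, the C11 acetate and C11 methyl, and the lactone C–O bond; then cut C7–C8 and C5–C10 of the cyclohexane in one operation, which leaves an acyclic δ-hydroxy enone held together by a temporary C3–C8 bond; cut that bond (vinylogous aldol) into a dienal and a methallyl ketone.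
Enabling feature: C6–O and C8–O are 1,3 across C7 in the cyclohexane (aldol retron), and the C8 carbonyl–C9–C10–C5 chain carries the C4=C3 isopropenyl alkene in the δ,ε position (oxy-Cope retron), with the vinyl and isopropenyl groups on adjacent carbons.
Forward: the chain is joined at C3–C8; a [3,3] shift then moves this link to C5–C10 and an aldol addition closes the cyclohexane at C7–C8; the lactone ring follows after C6 reduction; C11 is then hydroxylated, methylated and acetylated, and the C8 ester comes last.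
Stereochemistry: C8 (R) of the acyclic precursor is set by a chiral Lewis-base catalyst and relayed through a chair transition state to C5 and C10; C7 and C8 settle in a reversible aldol (equatorial); C6 comes from equatorial hydride attack; C11 from methylation on the convex face of the cis-fused lactone.

Key step: step 6

Remark: the (R,R) antipode of the bisphosphoramide in step 5 is assumed to direct attack on the Re face of the aldehyde (giving 8R); should the sense be opposite, the (S,S) antipode would be taken.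

**Route**

Step 1
Reactants: 1 (2E)-3-methylpent-2-en-4-yn-1-ol
Product: 2 (2E)-3-methylpenta-2,4-dien-1-ol
Conditions: H2 (1 atm), Pd/CaCO3 poisoned with Pb(OAc)2, quinoline, EtOAc, rt
Reagents that add atoms: none
Why: Partial hydrogenation of the terminal alkyne over poisoned palladium should stop at the vinyl group and leave the E trisubstituted alkene untouched.

Step 2
Reactants: 2 (2E)-3-methylpenta-2,4-dien-1-ol
Product: 3 (2E)-3-methylpenta-2,4-dienal
Conditions: MnO2 (excess), CH2Cl2, rt
Reagents that add atoms: none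
Why: Allylic alcohol oxidation with MnO2 should give the dienal without E/Z isomerisation or over-oxidation.

Step 3
Reactants: 4 methyl 4-chloro-4-oxobutanoate; 5 tributyl(2-methylprop-2-en-1-yl)stannane
Product: 6 methyl 6-methyl-4-oxohept-6-enoate
Conditions: PdCl2(PPh3)2 (2 mol %), THF, 60 °C
Reagents that add atoms: none
Why: Stille acylation, in which zerovalent palladium inserts into the acyl chloride, the methallyl group is transferred from tin and reductive elimination gives the β,γ-unsaturated ketone under neutral conditions that spare the ester and the alkene position.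

Step 4
Reactants: 6 methyl 6-methyl-4-oxohept-6-enoate
Product: 7 methyl (4Z)-4-[(tert-butyldimethylsilyl)oxy]-6-methylhepta-4,6-dienoate
Conditions: TBSOTf (1.2 equiv), Et3N (1.5 equiv), CH2Cl2, 0 °C
Reagents that add atoms: tert-butyldimethylsilyl trifluoromethanesulfonate, CC(C)(C)[Si](C)(C)OS(=O)(=O)C(F)(F)F
Why: Soft enolisation and O-silylation, in which C5 (allylic and α to the ketone) is the most acidic position, so that the conjugated 2-silyloxy diene should form in preference to the enol ether towards C7.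

Step 5
Reactants: 7 methyl (4Z)-4-[(tert-butyldimethylsilyl)oxy]-6-methylhepta-4,6-dienoate; 3 (2E)-3-methylpenta-2,4-dienal
Product: 8 methyl (5E,8R,9E)-8-hydroxy-6,10-dimethyl-4-oxododeca-5,9,11-trienoate
Conditions: SiCl4 (1.1 equiv), (R,R)-bisphosphoramide (pentane-1,5-diyl-linked 2,2'-binaphthyldiamine phosphoramide, 5 mol %), iPr2NEt (10 mol %), CH2Cl2, −78 °C; aqueous work-up
Reagents that add atoms: none
Why: Catalytic enantioselective vinylogous Mukaiyama aldol addition, in which the chiral Lewis-base-bound trichlorosilyl cation activates the aldehyde, the unsubstituted γ-carbon (C3) of the dienol ether adds 1,2 to the Re face to set C8 (R), and the regenerated enone alkene should form E.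

Step 6
Reactants: 8 methyl (5E,8R,9E)-8-hydroxy-6,10-dimethyl-4-oxododeca-5,9,11-trienoate
Product: 10 methyl 2-[(1S,3R,4S,6R)-4-ethenyl-6-hydroxy-4-methyl-2-oxo-3-(prop-1-en-2-yl)cyclohexyl]acetate, via keto aldehyde 9 (not isolated)
Conditions: KN(SiMe3)2 (2.2 equiv), 18-crown-6 (2.2 equiv), THF, −78 °C to 0 °C; AcOH (2.2 equiv), −78 °C; then MeOH, K2CO3 (0.3 equiv), 0 °C
Reagents that add atoms: none
Why: Proposed new method: two equivalents of base turn 8 into the C8 alkoxide/C7 cross-conjugated enolate dianion, so that the allyl half of the 3-oxido-1,5-diene (C10=C9–C8(O−)–C3–C4=C5) is an electron-rich oxidodiene that cannot depart as a stabilised dienolate; retro-vinylogous aldol cleavage should thus be shut off and the alkoxide-accelerated [3,3] shift should form C5–C10 while it breaks the temporary C3–C8 bond, after which protonation gives keto aldehyde 9 and carbonate in methanol lets the C7 enolate add to the freed C8 aldehyde. The closest known reaction types are the anionic oxy-Cope rearrangement of potassium 1,5-dien-3-olates and oxy-Cope/aldol tandem sequences; new is the use of the dianion of a vinylogous aldol adduct. The [3,3] shift closes no ring; the cyclohexane closes in the aldol step by a 6-(enolendo)-exo-trig addition of C7 to C8. C5 and C10 follow from the chair transition state with both alkenes E (C10 methyl axial; vinyl and the C6 enolate equatorial), and the axial C10 methyl forces the C8 oxygen equatorial, so that the (R)-carbinol should be relayed to 5R,10S; C7 and C8 settle in the reversible aldol with the acetate arm and the hydroxyl equatorial in the chair that keeps the isopropenyl group equatorial and the vinyl group axial. The step needs the [3,3] shift to win over fragmentation (secured by the enolate), C7 and not C5 as aldol donor (C5 is a hindered methine next to quaternary C10 and could close only a four-membered ring) and no epimerisation at C5 (mild carbonate conditions at low temperature).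

Step 7
Reactants: 10 methyl 2-[(1S,3R,4S,6R)-4-ethenyl-6-hydroxy-4-methyl-2-oxo-3-(prop-1-en-2-yl)cyclohexyl]acetate
Product: 11 methyl 2-[(1S,3R,4S,6R)-6-[(tert-butyldimethylsilyl)oxy]-4-ethenyl-4-methyl-2-oxo-3-(prop-1-en-2-yl)cyclohexyl]acetate
Conditions: TBSOTf (1.2 equiv), 2,6-lutidine (2 equiv), CH2Cl2, −78 °C
Reagents that add atoms: tert-butyldimethylsilyl trifluoromethanesulfonate, CC(C)(C)[Si](C)(C)OS(=O)(=O)C(F)(F)F
Why: Silylation of the secondary alcohol at low temperature should be faster than enol ether formation of the hindered ketone, and it blocks C8–O from lactonisation and from later enolate chemistry.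

Step 8
Reactants: 11 methyl 2-[(1S,3R,4S,6R)-6-[(tert-butyldimethylsilyl)oxy]-4-ethenyl-4-methyl-2-oxo-3-(prop-1-en-2-yl)cyclohexyl]acetate
Product: 13 (3aR,4R,6S,7R,7aR)-4-[(tert-butyldimethylsilyl)oxy]-6-ethenyl-6-methyl-7-(prop-1-en-2-yl)hexahydro-1-benzofuran-2(3H)-one, via hydroxy ester 12 (not isolated)
Conditions: LiBH(sec-Bu)3 (1.3 equiv), THF, −78 °C; 1 M HCl work-up; then camphorsulfonic acid (cat.), toluene, 40 °C
Reagents that add atoms: none
Why: Ketone reduction with a bulky trialkylborohydride, in which the axial vinyl group on C10 blocks the axial trajectory at C6 so that hydride should enter equatorially and give the axial C6 alcohol cis to the C7 acetate arm, which then closes the cis-fused γ-lactone by acid-catalysed lactonisation.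

Step 9
Reactants: 13 (3aR,4R,6S,7R,7aR)-4-[(tert-butyldimethylsilyl)oxy]-6-ethenyl-6-methyl-7-(prop-1-en-2-yl)hexahydro-1-benzofuran-2(3H)-one
Product: 14 (3R,3aR,4R,6S,7R,7aR)-4-[(tert-butyldimethylsilyl)oxy]-6-ethenyl-3-hydroxy-6-methyl-7-(prop-1-en-2-yl)hexahydro-1-benzofuran-2(3H)-one
Conditions: KN(SiMe3)2 (1.2 equiv), THF, −78 °C; 2-(phenylsulfonyl)-3-phenyloxaziridine (1.3 equiv); AcOH quench
Reagents that add atoms: 2-(phenylsulfonyl)-3-phenyloxaziridine, O=S(=O)(c1ccccc1)N1OC1c1ccccc1
Why: Enolate oxidation with an N-sulfonyloxaziridine should hydroxylate C11 from the convex face (cis to H7), although this centre is made planar again in step 10.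

Step 10
Reactants: 14 (3R,3aR,4R,6S,7R,7aR)-4-[(tert-butyldimethylsilyl)oxy]-6-ethenyl-3-hydroxy-6-methyl-7-(prop-1-en-2-yl)hexahydro-1-benzofuran-2(3H)-one
Product: 16 (3S,3aR,4R,6S,7R,7aR)-4-[(tert-butyldimethylsilyl)oxy]-6-ethenyl-3,6-dimethyl-2-oxo-7-(prop-1-en-2-yl)octahydro-1-benzofuran-3-yl acetate, via tertiary alcohol 15 (not isolated)
Conditions: LiN(iPr)2 (2.3 equiv), THF/DMPU, −78 °C to −40 °C; MeI (1.5 equiv), −78 °C to −20 °C; then Ac2O (4 equiv), 0 °C
Reagents that add atoms: iodomethane, CI; acetic anhydride, CC(=O)OC(C)=O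
Why: Alkylation of the α-oxido lactone enolate (dianion), in which MeI should approach C11 from the convex face of the cis-fused bicycle (the side of H6 and H7, away from C8) and so place methyl cis to H7 and oxygen cis to C8, followed by acetylation of the tertiary lithium alkoxide in the same flask.

Step 11
Reactants: 16 (3S,3aR,4R,6S,7R,7aR)-4-[(tert-butyldimethylsilyl)oxy]-6-ethenyl-3,6-dimethyl-2-oxo-7-(prop-1-en-2-yl)octahydro-1-benzofuran-3-yl acetate
Product: 17 (3S,3aS,4R,6S,7R,7aR)-6-ethenyl-4-hydroxy-3,6-dimethyl-2-oxo-7-(prop-1-en-2-yl)octahydro-1-benzofuran-3-yl acetate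
Conditions: HF·pyridine, pyridine, THF, 0 °C to rt
Reagents that add atoms: none
Why: Buffered fluoride cleavage of the secondary silyl ether should leave the tertiary acetate, the lactone and the three alkenes untouched.

Step 12
Reactants: 17 (3S,3aS,4R,6S,7R,7aR)-6-ethenyl-4-hydroxy-3,6-dimethyl-2-oxo-7-(prop-1-en-2-yl)octahydro-1-benzofuran-3-yl acetate; 18 3-methylbut-3-enoic acid
Product: 19 (3S,3aS,4R,6S,7R,7aR)-3-(acetyloxy)-6-ethenyl-3,6-dimethyl-2-oxo-7-(prop-1-en-2-yl)octahydro-1-benzofuran-4-yl 3-methylbut-3-enoate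
Conditions: EDC·HCl (1.5 equiv), DMAP (0.1 equiv), CH2Cl2, 0 °C
Reagents that add atoms: none
Why: Steglich esterification of the equatorial C8 hydroxyl, in which low temperature and little DMAP should limit migration of the β,γ-alkene of the acyl group into conjugation.

**Compound list**

1 | (2E)-3-methylpent-2-en-4-yn-1-ol | OC/C=C(\C)C#C | starting material
2 | (2E)-3-methylpenta-2,4-dien-1-ol | OC/C=C(\C)C=C | intermediate
3 | (2E)-3-methylpenta-2,4-dienal | O=C/C=C(\C)C=C | intermediate
4 | methyl 4-chloro-4-oxobutanoate | COC(=O)CCC(Cl)=O | starting material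
5 | tributyl(2-methylprop-2-en-1-yl)stannane | CCCC[Sn](CCCC)(CCCC)CC(C)=C | starting material
6 | methyl 6-methyl-4-oxohept-6-enoate | COC(=O)CCC(=O)CC(C)=C | intermediate
7 | methyl (4Z)-4-[(tert-butyldimethylsilyl)oxy]-6-methylhepta-4,6-dienoate | COC(=O)CC/C(O[Si](C)(C)C(C)(C)C)=C/C(C)=C | intermediate
8 | methyl (5E,8R,9E)-8-hydroxy-6,10-dimethyl-4-oxododeca-5,9,11-trienoate | COC(=O)CCC(=O)/C=C(\C)C[C@@H](O)/C=C(\C)C=C | intermediate
9 | methyl (5R,6S)-6-ethenyl-6-methyl-4,8-dioxo-5-(prop-1-en-2-yl)octanoate (keto aldehyde) | C=C[C@](C)(CC=O)[C@@H](C(C)=C)C(=O)CCC(=O)OC | intermediate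
10 | methyl 2-[(1S,3R,4S,6R)-4-ethenyl-6-hydroxy-4-methyl-2-oxo-3-(prop-1-en-2-yl)cyclohexyl]acetate | C=C[C@]1(C)C[C@@H](O)[C@H](CC(=O)OC)C(=O)[C@@H]1C(C)=C | intermediate
11 | methyl 2-[(1S,3R,4S,6R)-6-[(tert-butyldimethylsilyl)oxy]-4-ethenyl-4-methyl-2-oxo-3-(prop-1-en-2-yl)cyclohexyl]acetate | C=C[C@]1(C)C[C@@H](O[Si](C)(C)C(C)(C)C)[C@H](CC(=O)OC)C(=O)[C@@H]1C(C)=C | intermediate
12 | methyl 2-[(1R,2R,3R,4S,6R)-6-[(tert-butyldimethylsilyl)oxy]-4-ethenyl-2-hydroxy-4-methyl-3-(prop-1-en-2-yl)cyclohexyl]acetate (hydroxy ester) | C=C[C@]1(C)C[C@@H](O[Si](C)(C)C(C)(C)C)[C@H](CC(=O)OC)[C@H](O)[C@@H]1C(C)=C | intermediate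
13 | (3aR,4R,6S,7R,7aR)-4-[(tert-butyldimethylsilyl)oxy]-6-ethenyl-6-methyl-7-(prop-1-en-2-yl)hexahydro-1-benzofuran-2(3H)-one | C=C[C@]1(C)C[C@@H](O[Si](C)(C)C(C)(C)C)[C@H]2[C@H](OC(=O)C2)[C@@H]1C(C)=C | intermediate
14 | (3R,3aR,4R,6S,7R,7aR)-4-[(tert-butyldimethylsilyl)oxy]-6-ethenyl-3-hydroxy-6-methyl-7-(prop-1-en-2-yl)hexahydro-1-benzofuran-2(3H)-one | C=C[C@]1(C)C[C@@H](O[Si](C)(C)C(C)(C)C)[C@H]2[C@H](OC(=O)[C@@H]2O)[C@@H]1C(C)=C | intermediate
15 | (3S,3aR,4R,6S,7R,7aR)-4-[(tert-butyldimethylsilyl)oxy]-6-ethenyl-3-hydroxy-3,6-dimethyl-7-(prop-1-en-2-yl)hexahydro-1-benzofuran-2(3H)-one (tertiary alcohol) | C=C[C@]1(C)C[C@@H](O[Si](C)(C)C(C)(C)C)[C@H]2[C@H](OC(=O)[C@@]2(C)O)[C@@H]1C(C)=C | intermediate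
16 | (3S,3aR,4R,6S,7R,7aR)-4-[(tert-butyldimethylsilyl)oxy]-6-ethenyl-3,6-dimethyl-2-oxo-7-(prop-1-en-2-yl)octahydro-1-benzofuran-3-yl acetate | C=C[C@]1(C)C[C@@H](O[Si](C)(C)C(C)(C)C)[C@H]2[C@H](OC(=O)[C@@]2(C)OC(C)=O)[C@@H]1C(C)=C | intermediate
17 | (3S,3aS,4R,6S,7R,7aR)-6-ethenyl-4-hydroxy-3,6-dimethyl-2-oxo-7-(prop-1-en-2-yl)octahydro-1-benzofuran-3-yl acetate | C=C[C@]1(C)C[C@@H](O)[C@H]2[C@H](OC(=O)[C@@]2(C)OC(C)=O)[C@@H]1C(C)=C | intermediate
18 | 3-methylbut-3-enoic acid | C=C(C)CC(=O)O | starting material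
19 | (3S,3aS,4R,6S,7R,7aR)-3-(acetyloxy)-6-ethenyl-3,6-dimethyl-2-oxo-7-(prop-1-en-2-yl)octahydro-1-benzofuran-4-yl 3-methylbut-3-enoate | C=C[C@]1(C)C[C@@H](OC(=O)CC(=C)C)[C@H]2[C@H](OC(=O)[C@@]2(C)OC(C)=O)[C@@H]1C(=C)C | target

**Step count and risks**

Total step count: 12. Longest linear sequence: 10 steps (steps 3 to 12, from 4 to 19); steps 1 and 2 make the dienal that enters at step 5.

Steps most likely to fail:

Step 6 (Proposed new method). The dianion may fail to form cleanly, the alkoxide may fragment by retro-vinylogous aldol cleavage before the [3,3] shift, or the C5 configuration may be lost by enolisation during the aldol stage. The fallback uses known reactions and sets out from 8. Silylation of the C8 hydroxyl (TMSCl, imidazole) would give the trimethylsilyl ether F1. Kinetic enolisation at C7 with LiN(iPr)2 and trapping with TBSCl would give the cross-conjugated silyl dienol ether F2. Methanolysis of the trimethylsilyl ether (K2CO3, MeOH, 0 °C) would give the free carbinol F3. Anionic oxy-Cope rearrangement of its potassium alkoxide (KH, 18-crown-6, THF, then AcOH), whose allyl half is no longer a leaving dienolate, would give the aldehyde silyl enol ether F4. An intramolecular Mukaiyama aldol addition (BF3·OEt2, CH2Cl2, −78 °C, then brief K2CO3/MeOH equilibration of C7 and C8) would bring the route back at 10.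

Step 10. Dianion formation may be incomplete, the alkoxide may be methylated on oxygen, or facial selectivity at C11 may be poor. The fallback sets out from 14. Silylation (TESOTf, 2,6-lutidine) would give the triethylsilyl ether F5. Methylation of its simple lactone enolate (LiN(iPr)2, MeI, −78 °C) from the convex face would give the methylated silyl ether F6. Selective removal of the triethylsilyl group (HF·pyridine, pyridine, 0 °C) would give 15, now isolated, and acetylation (Ac2O, Et3N, DMAP) would return to the route at 16.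

Step 12. The β,γ-alkene of the acyl group may migrate into conjugation during activation of the acid. The fallback sets out from 17. Acylation with 3-methylbut-2-enoyl chloride (pyridine, DMAP, CH2Cl2) would give the conjugated ester F7. Photochemical deconjugation (254 nm, cat. 1,2-dimethylimidazole, CH2Cl2) would move the alkene out of conjugation and arrive at 19.

Further compounds

F1 | step 6 | methyl (5E,8R,9E)-6,10-dimethyl-4-oxo-8-[(trimethylsilyl)oxy]dodeca-5,9,11-trienoate | COC(=O)CCC(=O)/C=C(\C)C[C@@H](O[Si](C)(C)C)/C=C(\C)C=C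
F2 | step 6 | methyl (3E,5E,8R,9E)-4-[(tert-butyldimethylsilyl)oxy]-6,10-dimethyl-8-[(trimethylsilyl)oxy]dodeca-3,5,9,11-tetraenoate | COC(=O)C\C=C(O[Si](C)(C)C(C)(C)C)/C=C(\C)C[C@@H](O[Si](C)(C)C)/C=C(\C)C=C
F3 | step 6 | methyl (3E,5E,8R,9E)-4-[(tert-butyldimethylsilyl)oxy]-8-hydroxy-6,10-dimethyldodeca-3,5,9,11-tetraenoate | COC(=O)C\C=C(O[Si](C)(C)C(C)(C)C)/C=C(\C)C[C@@H](O)/C=C(\C)C=C
F4 | step 6 | methyl (3E,5R,6S)-4-[(tert-butyldimethylsilyl)oxy]-6-ethenyl-6-methyl-8-oxo-5-(prop-1-en-2-yl)oct-3-enoate | C=C[C@](C)(CC=O)[C@@H](C(C)=C)/C(O[Si](C)(C)C(C)(C)C)=C\CC(=O)OC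
F5 | step 10 | (3R,3aR,4R,6S,7R,7aR)-4-[(tert-butyldimethylsilyl)oxy]-6-ethenyl-6-methyl-7-(prop-1-en-2-yl)-3-[(triethylsilyl)oxy]hexahydro-1-benzofuran-2(3H)-one | C=C[C@]1(C)C[C@@H](O[Si](C)(C)C(C)(C)C)[C@H]2[C@H](OC(=O)[C@@H]2O[Si](CC)(CC)CC)[C@@H]1C(C)=C
F6 | step 10 | (3S,3aR,4R,6S,7R,7aR)-4-[(tert-butyldimethylsilyl)oxy]-6-ethenyl-3,6-dimethyl-7-(prop-1-en-2-yl)-3-[(triethylsilyl)oxy]hexahydro-1-benzofuran-2(3H)-one | C=C[C@]1(C)C[C@@H](O[Si](C)(C)C(C)(C)C)[C@H]2[C@H](OC(=O)[C@@]2(C)O[Si](CC)(CC)CC)[C@@H]1C(C)=C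
F7 | step 12 | (3S,3aS,4R,6S,7R,7aR)-3-(acetyloxy)-6-ethenyl-3,6-dimethyl-2-oxo-7-(prop-1-en-2-yl)octahydro-1-benzofuran-4-yl 3-methylbut-2-enoate | C=C[C@]1(C)C[C@@H](OC(=O)C=C(C)C)[C@H]2[C@H](OC(=O)[C@@]2(C)OC(C)=O)[C@@H]1C(C)=C
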